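Readings and results come from a simulation with constants of no real substance; scatter was added.

I had no rate constants to start from, so I looked in the earlier runs for one number that could stand in for them.

in all of them: D 0.50 M

|  | J | remark | time |
|---|---|---|---|
| beta | 0.26 equiv | run made earlier |  |
| epsilon | 1.9 equiv | run made earlier |  |
| dawn | 2.80 equiv |  | 20 h |
| summer | 1.40 equiv |  | 20 h |
| winter | 1.00 equiv |  | 20 h |
| autumn | 0.700 equiv |  | 20 h |
| midnight | 0.350 equiv |  | 20 h |

| run | time / h | L / % | D / % |
|---|---|---|---|
| beta | 2.00 | 2.1 | 72.3 |
| beta | 5.00 | 6.3 | 49.3 |
| beta | 10.0 | 9.1 | 30.8 |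
| beta | 15.0 | 8.3 | 24.5 |
| epsilon | 2.00 | 11.4 | 69.4 |
| epsilon | 5.00 | 33.4 | 30.3 |
| epsilon | 10.0 | 59.8 | 0 |
| epsilon | 15.0 | 68.1 | 0 |

(each reading ± 0.3 percentage points)

- as a solid, counted per litre of solution: D
- at the start none of D is in solution
- what has only dissolved of D counts as not reacted

- the flasks put in order of amount of L, in percent of the D charged, best first, at 20 h (dawn / summer / winter / autumn / midnight)
- the amount of L, in percent of the D charged of the flask you put first, at 20 h
- the amount of L, in percent of the D charged of the flask you put last, at 20 h

I followed one molecule of J and asked for its chance of being found as L at a reading. The beta run gave, at its highest reading of L,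

share = 9.1% / 0.26 equiv = 0.350

I called this L per equivalent of J charged the capture share, a net yield on the J charged and not a selectivity, since it counts neither the J left unused nor the L already lost. The epsilon run, at its last reading, gave 0.358, so I multiplied the share by each charge of J:

midnight 12.2%, autumn 24.5%, winter 35.0%, summer 49.0%, dawn 98.0%

Was one number enough? For the order I took it to be, but not for the ends. The epsilon run still had 31.9% of its D standing as neither D nor L at its last reading, and L in the beta run fell from 9.1% to 8.3%, so I held the dawn and midnight figures as upper limits.

The forecast, which read “L plateaus near 0.35 per equivalent of J”, gave dawn > summer > winter > autumn > midnight, with 78% and 10%, both lower than my limits.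

The flasks gave dawn > summer > winter > autumn > midnight, with 80.2% in dawn and 11.0% in midnight.

    D ⇌ X, rate k1*(cs1 - [X]) while solid is left; crystals form when [X] > cs1 (solubility = 0.290 M, k = 0.00520 /min)
    D + L → E (k = 0.00500 /M/min)
    X + J → L (k = 0.0120 /M/min)
    J → Z (k = 0.00150 /min)

At the asked time the share read 0.314 in midnight, 0.406 in autumn and 0.286 in dawn, against the 0.350 I carried, so the number held the order but not the amounts. It has no place for the step that takes D and L to E: in midnight L was being made at 0.174 of the rate at which it was used up, with 15.5% of D present. A neighbour of midnight charged with 0.210 equiv of J reckoned to 7.35% and held 5.76% of L, a share of 0.274, lower than midnight's, with 25.0% of D still there.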